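I asked how much slower one hand was than the other, not how long either took.

| flask | left-handed substrate | right-handed substrate | reagent | racemization catalyst | temperature | remark | time |
|---|---|---|---|---|---|---|---|
| south | 20 mM | 20 mM | 22 mM | 34 µM | 10 °C | run made earlier |  |
| north-west | 20 mM | 20 mM | 88 mM | 34 µM | 40 °C | run made earlier |  |
| south-west | 40 mM | 40 mM | 44 mM | 34 µM | 10 °C | run made earlier |  |
| green | 20 mM | 20 mM | 44.0 mM | 34 µM | 15 °C |  | 12 min |
| amber | 20 mM | 20 mM | 44.0 mM | 34 µM | 65 °C |  | 12 min |
| teal | 20 mM | 20 mM | 44.0 mM | 34 µM | 40 °C |  | 12 min |

The three flasks differ in temperature, so I looked in the earlier runs for what temperature changes.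

- south (time / min: left-handed product / %, right-handed product / %, left-handed substrate / %): 1.00: 1, 3, 49; 1.50: 2, 2, 49; 2.50: 2, 1, 49; 4.00: 3, 1, 45; 8.00: 4, 3, 48; 12.0: 7, 2, 42
- north-west (time / min: left-handed product / %, right-handed product / %, left-handed substrate / %): 0.667: 10, 7, 37; 1.33: 16, 4, 32; 2.00: 27, 12, 28; 2.50: 32, 15, 23; 3.00: 33, 20, 17; 4.00: 35, 22, 15
- south-west (time / min: left-handed product / %, right-handed product / %, left-handed substrate / %): 2.50: 2, 3, 47; 5.00: 8, 4, 44; 8.00: 12, 6, 41; 10.0: 11, 3, 39; 12.0: 13, 1, 35

(each reading ± 2 percentage points)

- reagent is single-handed; left-handed substrate and right-handed substrate are mirror images of each other, charged as a racemate, each of them at the stated concentration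
- the analysis behind the earlier runs scatters by 2 percentage points, standard deviation
- candidate steps: left-handed substrate + racemization catalyst <-> right-handed substrate + racemization catalyst; reagent + right-handed substrate -> right-handed product; racemization catalyst -> spent catalyst; reagent + left-handed substrate -> left-handed product
- an excess is below zero if the other one leads
- the handed part of reagent does not stay in what it makes, so the products of the two hands are mirror images too

In the north-west run, left-handed substrate and left-handed product together still read 50.0% at 4.00 min, half of the charge, so I saw no sign of one hand turning into the other there. Each substrate then falls as k c(reagent) c(substrate). Dividing the two rates removes both time and c(reagent): the logarithm of the left-handed fraction remaining, over that of the right-handed, is the ratio of the two constants. Summed over the six north-west readings, this gave 2.24, a reading of the selectivity factor at 40 °C. With equal substrates, the first product carries an excess of the factor less one over the factor plus one, here 38.3%, so I expected teal, at 40 °C, to start there and then lose excess as its left-handed substrate thinned.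

But the cold runs read this factor poorly. In the south-west run, right-handed product read 1% at 12.0 min against a scatter of 2 percentage points. Its noisy ratio to left-handed product still stood higher than the factor at 40 °C, so I put the coldest flask, green, first.

- the best flask by excess of left-handed product over right-handed product; "all alike" if 1.5 percentage points covers them all (green / amber / teal / all alike)
- excess of left-handed product over right-handed product at the end, green
- excess of left-handed product over right-handed product at the end, amber
- excess of left-handed product over right-handed product at the end, teal

The forecast said green 44%, amber 7%, teal 24%, best green: “Excess then falls with conversion and with temperature”.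

The simulation gave green 59.9%, amber 2.21%, teal 23.7%, best green, so green stood 16 points above the forecast.

    left-handed substrate + racemization catalyst ⇌ right-handed substrate + racemization catalyst, rate k1*[racemization catalyst]*[left-handed substrate] forward; the back reaction follows from the equilibrium constant (k = 1200 M⁻¹ min⁻¹, Ea = 58.0 kJ mol⁻¹)
    reagent + right-handed substrate → right-handed product (k = 2.02 M⁻¹ min⁻¹, Ea = 67.0 kJ mol⁻¹)
    racemization catalyst → spent catalyst (k = 0.945 min⁻¹, Ea = 82.0 kJ mol⁻¹)
    reagent + left-handed substrate → left-handed product (k = 4.61 M⁻¹ min⁻¹, Ea = 45.0 kJ mol⁻¹)
    (constants at 40 °C)

Green's own leftovers, divided the same way, gave a factor of 4.33, higher than the 2.24 read at 40 °C. The neighbouring flask, green run at 40 °C, kept 22% of its left-handed substrate. Raising that fraction to the power one over 2.24 gave 51.2% of its right-handed substrate remaining, and the neighbour held 51%. Those two leftovers made a reckoned excess of 23.0%, and the neighbour ended at 23.7%.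

The readings were computed with made-up constants; scatter was added.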